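## Retrosynthetic overview

1. Target 31 ⇐ saponification of diester 29 ⇐ MnO2 oxidation of carbinol 28. The enone is cut at the aryl-C(O)–CH= bond (alkenylzinc + aldehyde), not by aldol/HWE, because the (2Z,4Z)-6-oxohexadienoate an aldol would need is stereolabile (oxa-6π closure to a 2H-pyran).
2. 28 ⇐ salicylaldehyde 15 + (E)-trienylzinc made by syn-hydroboration of the (Z,Z)-dienyne 21; 21 ⇐ Negishi ethynylation ⇐ Still–Gennari olefination of (Z)-3-iodoacrolein.
3. 15 ⇐ phenol-directed ortho-formylation of 12 (only free ortho position); enoate arm ⇐ 9-BBN / B-alkyl Suzuki on the terminal alkene of 7.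
4. Key step: benzylic stereocentre ⇐ Ni-catalysed asymmetric hydrovinylation of vinylarene 5 with ethylene (5 from 5-methoxysalicylaldehyde 1).
5. No ring is formed; the benzene ring is bought in 1.

Assumption: the phosphoramidite L = (Sa,Rc,Rc)-(1,1'-binaphthalene-2,2'-diyl) N,N-bis(1-phenylethyl)phosphoramidite is taken as the antipode that gives (R)-7; if the first run shows the opposite sense, the mirror-image ligand is used and nothing else changes.

Numbers are given to substrates, to every reagent that contributes non-hydrogen atoms to a product or intermediate, and to intermediates and products.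

## Route

Step 1
Reactants: 1 2-hydroxy-5-methoxybenzaldehyde; 2 chloromethyl methyl ether
Product: 3 5-methoxy-2-(methoxymethoxy)benzaldehyde
Conditions: MOMCl, i-Pr2NEt, CH2Cl2, 0 °C to rt
Reagents that add atoms: chloromethyl methyl ether 2, COCCl
Why: Williamson-type O-alkylation (MOM protection) masks the acidic phenol, which would quench the ylide and the cationic nickel hydride of steps 2–3, and the acetal survives base, borane and palladium.

Step 2
Reactants: 3 5-methoxy-2-(methoxymethoxy)benzaldehyde; 4 methyltriphenylphosphonium bromide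
Product: 5 4-methoxy-1-(methoxymethoxy)-2-vinylbenzene
Conditions: Ph3PCH3Br, KOt-Bu, THF, 0 °C to rt
Reagents that add atoms: methyltriphenylphosphonium bromide 4, C[P+](c1ccccc1)(c1ccccc1)c1ccccc1.[Br-]
Why: Wittig methylenation of a non-enolisable aryl aldehyde gives the vinylarene needed for the key step.

Step 3
Reactants: 5 4-methoxy-1-(methoxymethoxy)-2-vinylbenzene; 6 ethylene
Product: 7 (R)-2-(but-3-en-2-yl)-4-methoxy-1-(methoxymethoxy)benzene
Conditions: [Ni(C3H5)Br]2 (1 mol%), L (2 mol%), Na[B(3,5-(CF3)2C6H3)4] (2.5 mol%), C2H4 (1 atm), CH2Cl2, −78 °C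
Reagents that add atoms: ethylene 6, C=C
Why: Ni-catalysed asymmetric hydrovinylation (RajanBabu heterodimerisation): the cationic phosphoramidite–nickel hydride adds to the styrene to give an η3-benzylnickel, ethylene inserts at the benzylic carbon on the face left open by the ligand and β-hydride elimination releases the 3-arylbut-1-ene, so the (R) benzylic centre is set directly from ethylene, with −78 °C suppressing isomerisation to the 2-arylbut-2-ene and ortho-alkoxy vinylarenes being accepted substrates.

Step 4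
Reactants: 7 (R)-2-(but-3-en-2-yl)-4-methoxy-1-(methoxymethoxy)benzene; 8 9-borabicyclo[3.3.1]nonane (9-BBN); 9 methyl (E)-3-iodoacrylate
Product: 11 methyl (R,E)-6-[5-methoxy-2-(methoxymethoxy)phenyl]hept-2-enoate, via alkylborane 10 (not isolated)
Conditions: 9-BBN dimer, THF, 0 °C to rt; then 9, Pd(dppf)Cl2 (5 mol%), AsPh3 (5 mol%), Cs2CO3, DMF/THF/H2O, rt
Reagents that add atoms: methyl (E)-3-iodoacrylate 9, COC(=O)/C=C/I; 9-BBN 8, B1C2CCCC1CCC2
Why: Anti-Markovnikov hydroboration with 9-BBN followed by B-alkyl Suzuki–Miyaura coupling with the vinyl iodide (retention of E geometry, room temperature) adds the whole enoate arm in one pot, the boron of 8 staying only in 10 and the benzylic stereocentre being untouched and no longer allylic afterwards.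

Step 5
Reactants: 11 methyl (R,E)-6-[5-methoxy-2-(methoxymethoxy)phenyl]hept-2-enoate
Product: 12 methyl (R,E)-6-(2-hydroxy-5-methoxyphenyl)hept-2-enoate
Conditions: HCl (1.25 M in MeOH, 0.5 equiv), MeOH, 40 °C
Reagents that add atoms: none
Why: Acid-catalysed acetal exchange (MOM cleavage) with methanol as acceptor frees the phenol, while the methyl ester cannot transesterify to anything else and the stereocentre is not acidic.

Step 6
Reactants: 12 methyl (R,E)-6-(2-hydroxy-5-methoxyphenyl)hept-2-enoate; 13 paraformaldehyde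
Product: 15 methyl (R,E)-6-(3-formyl-2-hydroxy-5-methoxyphenyl)hept-2-enoate, via benzylic alcohol 14 (not isolated)
Conditions: MgCl2, Et3N, (CH2O)n, MeCN, 80 °C
Reagents that add atoms: paraformaldehyde 13, C=O
Why: Casnati–Skattebøl ortho-formylation: the magnesium phenoxide delivers formaldehyde to the only free ortho position (para is blocked by OMe) and the benzylic alkoxide is oxidised by a second formaldehyde through Oppenauer-type hydride transfer, the remote enoate being inert.

Step 7
Reactants: 16 ethyl (Z)-3-iodoacrylate; 17 methyl bis(2,2,2-trifluoroethyl)phosphonoacetate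
Product: 19 methyl (2Z,4Z)-5-iodopenta-2,4-dienoate, via iodoacrolein 18 (not isolated)
Conditions: i-Bu2AlH, CH2Cl2, −78 °C; then 17, KN(SiMe3)2, 18-crown-6, THF, −78 °C
Reagents that add atoms: methyl bis(2,2,2-trifluoroethyl)phosphonoacetate 17, COC(=O)CP(=O)(OCC(F)(F)F)OCC(F)(F)F
Why: Half-reduction of the ester at −78 °C and Still–Gennari (Z-selective Horner–Wadsworth–Emmons) olefination of the cold aldehyde: the electron-poor trifluoroethyl phosphonate with a dissociated potassium counter-ion eliminates fast from the kinetic adduct, giving the new 2Z alkene while the existing Z iodoalkene is kept at low temperature.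

Step 8
Reactants: 19 methyl (2Z,4Z)-5-iodopenta-2,4-dienoate; 20 ethynylmagnesium bromide
Product: 21 methyl (2Z,4Z)-hepta-2,4-dien-6-ynoate
Conditions: HC≡CMgBr, ZnBr2, THF, 0 °C; then 19, Pd(PPh3)4 (5 mol%), THF, 0 °C to rt
Reagents that add atoms: ethynylmagnesium bromide 20, C#C[Mg]Br
Why: Negishi coupling of the alkenyl iodide with ethynylzinc bromide proceeds with retention of alkene geometry under zerovalent palladium at or below room temperature and gives the terminal enyne directly, the ester being inert to the alkynylzinc.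

Step 9
Reactants: 15 methyl (R,E)-6-(3-formyl-2-hydroxy-5-methoxyphenyl)hept-2-enoate; 21 methyl (2Z,4Z)-hepta-2,4-dien-6-ynoate; 22 borane–dimethyl sulfide; 23 cyclohexene; 24 diethylzinc
Product: 28 methyl (R,E)-6-{2-hydroxy-3-[(2E,4Z,6Z)-1-hydroxy-8-methoxy-8-oxoocta-2,4,6-trien-1-yl]-5-methoxyphenyl}hept-2-enoate (both carbinol epimers), via dicyclohexylborane 25 (not isolated), via trienylborane 26 (not isolated), via trienylzinc 27 (not isolated)
Conditions: BH3·SMe2, cyclohexene, THF, 0 °C; 21, 0 °C to rt; Et2Zn, hexane, −78 °C; then 15 (pre-treated with 1 equiv Et2Zn), Me2NCH2CH2OH (10 mol%), toluene, −20 to 0 °C; aq. NH4Cl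
Reagents that add atoms: dienyne 21, COC(=O)/C=C\C=C/C#C; borane–dimethyl sulfide 22, C[S+](C)[BH3-]; cyclohexene 23, C1=CCCCC1; diethylzinc 24, CC[Zn]CC
Why: Oppolzer–Srebnik sequence: syn-hydroboration puts boron on the terminal alkyne carbon (fixing both the regiochemistry and the new E alkene), boron-to-zinc exchange gives the alkenyl(ethyl)zinc, and this adds to the zinc-phenoxide-activated aldehyde but not to esters, so the aryl-C–CH= bond is made without protecting groups, the carbinol centre being formed as a mixture that step 10 erases and the boron, cyclohexyl, zinc and ethyl groups of 22–24 ending up only in 25–27 and the by-products.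

Step 10
Reactants: 28 methyl (R,E)-6-{2-hydroxy-3-[(2E,4Z,6Z)-1-hydroxy-8-methoxy-8-oxoocta-2,4,6-trien-1-yl]-5-methoxyphenyl}hept-2-enoate
Product: 29 methyl (R,E)-6-{2-hydroxy-5-methoxy-3-[(2E,4Z,6Z)-8-methoxy-8-oxoocta-2,4,6-trienoyl]phenyl}hept-2-enoate
Conditions: MnO2 (activated, 20 equiv), CH2Cl2, rt, dark
Reagents that add atoms: none
Why: MnO2 oxidises the doubly activated (benzylic and allylic) alcohol to the hydrogen-bonded 2-hydroxyaryl ketone under neutral conditions that leave the Z,Z-diene and both esters alone.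

Step 11
Reactants: 29 methyl (R,E)-6-{2-hydroxy-5-methoxy-3-[(2E,4Z,6Z)-8-methoxy-8-oxoocta-2,4,6-trienoyl]phenyl}hept-2-enoate; 30 lithium hydroxide
Product: 31 (2Z,4Z,6E)-8-{3-[(2R,5E)-6-carboxyhex-5-en-2-yl]-2-hydroxy-5-methoxyphenyl}-8-oxoocta-2,4,6-trienoic acid
Conditions: LiOH·H2O (6 equiv), THF/H2O 3:1, 0 °C to rt, dark; then 0.5 M HCl to pH 3 at 0 °C
Reagents that add atoms: lithium hydroxide 30, [Li+].[OH-]
Why: Saponification of both methyl esters by acyl–oxygen cleavage; the substrate reacts as its phenoxide, which deactivates the enone (2'-hydroxychalcone-type phenoxides are stable to hydroxide), Z-polyenoates such as 13-cis-retinoates are saponified without isomerisation, and the triene carries no sp3 C–H that could allow deconjugation.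

## Compound list

1 | 2-hydroxy-5-methoxybenzaldehyde | COc1ccc(O)c(C=O)c1 | starting material
2 | chloromethyl methyl ether | COCCl | starting material
3 | 5-methoxy-2-(methoxymethoxy)benzaldehyde | COCOc1ccc(OC)cc1C=O | intermediate
4 | methyltriphenylphosphonium bromide | C[P+](c1ccccc1)(c1ccccc1)c1ccccc1.[Br-] | starting material
5 | 4-methoxy-1-(methoxymethoxy)-2-vinylbenzene | COCOc1ccc(OC)cc1C=C | intermediate
6 | ethylene | C=C | starting material
7 | (R)-2-(but-3-en-2-yl)-4-methoxy-1-(methoxymethoxy)benzene | COCOc1ccc(OC)cc1[C@H](C)C=C | intermediate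
8 | 9-borabicyclo[3.3.1]nonane (used as its dimer) | B1C2CCCC1CCC2 | starting material
9 | methyl (E)-3-iodoacrylate | COC(=O)/C=C/I | starting material
10 | (R)-9-{3-[5-methoxy-2-(methoxymethoxy)phenyl]butyl}-9-borabicyclo[3.3.1]nonane | COCOc1ccc(OC)cc1[C@H](C)CCB1C2CCCC1CCC2 | intermediate (not isolated)
11 | methyl (R,E)-6-[5-methoxy-2-(methoxymethoxy)phenyl]hept-2-enoate | COCOc1ccc(OC)cc1[C@H](C)CC/C=C/C(=O)OC | intermediate
12 | methyl (R,E)-6-(2-hydroxy-5-methoxyphenyl)hept-2-enoate | COc1ccc(O)c([C@H](C)CC/C=C/C(=O)OC)c1 | intermediate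
13 | paraformaldehyde (formaldehyde source) | C=O | starting material
14 | methyl (R,E)-6-[2-hydroxy-3-(hydroxymethyl)-5-methoxyphenyl]hept-2-enoate | COc1cc(CO)c(O)c([C@H](C)CC/C=C/C(=O)OC)c1 | intermediate (not isolated)
15 | methyl (R,E)-6-(3-formyl-2-hydroxy-5-methoxyphenyl)hept-2-enoate | COc1cc(C=O)c(O)c([C@H](C)CC/C=C/C(=O)OC)c1 | intermediate
16 | ethyl (Z)-3-iodoacrylate | CCOC(=O)/C=C\I | starting material
17 | methyl bis(2,2,2-trifluoroethyl)phosphonoacetate | COC(=O)CP(=O)(OCC(F)(F)F)OCC(F)(F)F | starting material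
18 | (Z)-3-iodoacrolein | O=C/C=C\I | intermediate (not isolated)
19 | methyl (2Z,4Z)-5-iodopenta-2,4-dienoate | COC(=O)/C=C\C=C/I | intermediate
20 | ethynylmagnesium bromide | C#C[Mg]Br | starting material
21 | methyl (2Z,4Z)-hepta-2,4-dien-6-ynoate | COC(=O)/C=C\C=C/C#C | intermediate
22 | borane–dimethyl sulfide | C[S+](C)[BH3-] | starting material
23 | cyclohexene | C1=CCCCC1 | starting material
24 | diethylzinc | CC[Zn]CC | starting material
25 | dicyclohexylborane | B(C1CCCCC1)C1CCCCC1 | intermediate (not isolated)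
26 | methyl (2Z,4Z,6E)-7-(dicyclohexylboranyl)hepta-2,4,6-trienoate | COC(=O)/C=C\C=C/C=C/B(C1CCCCC1)C1CCCCC1 | intermediate (not isolated)
27 | ethyl[(1E,3Z,5Z)-7-methoxy-7-oxohepta-1,3,5-trien-1-yl]zinc | COC(=O)/C=C\C=C/C=C/[Zn]CC | intermediate (not isolated)
28 | methyl (R,E)-6-{2-hydroxy-3-[(2E,4Z,6Z)-1-hydroxy-8-methoxy-8-oxoocta-2,4,6-trien-1-yl]-5-methoxyphenyl}hept-2-enoate (both carbinol epimers) | COc1cc(C(O)/C=C/C=C\C=C/C(=O)OC)c(O)c([C@H](C)CC/C=C/C(=O)OC)c1 | intermediate
29 | methyl (R,E)-6-{2-hydroxy-5-methoxy-3-[(2E,4Z,6Z)-8-methoxy-8-oxoocta-2,4,6-trienoyl]phenyl}hept-2-enoate | COc1cc(C(=O)/C=C/C=C\C=C/C(=O)OC)c(O)c([C@H](C)CC/C=C/C(=O)OC)c1 | intermediate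
30 | lithium hydroxide (as monohydrate) | [Li+].[OH-] | starting material
31 | (2Z,4Z,6E)-8-{3-[(2R,5E)-6-carboxyhex-5-en-2-yl]-2-hydroxy-5-methoxyphenyl}-8-oxoocta-2,4,6-trienoic acid | COc1cc(C(=O)/C=C/C=C\C=C/C(=O)O)c(O)c([C@H](C)CC/C=C/C(=O)O)c1 | target

## Step count and risk

Total: 11 steps (9 in the main line, 2 for dienyne 21).
Longest linear sequence: 9 steps (1 → 3 → 5 → 7 → 11 → 12 → 15 → 28 → 29 → 31).

The three steps most likely to fail:

**Step 9 (hydroboration / boron-to-zinc exchange / addition).** The electron-poor, volatile dienyne may hydroborate sluggishly or lose Z geometry, and the trienylzinc may transfer poorly to the chelated aldehyde. Fallback: add the triene as an alkenylchromium reagent (Nozaki–Hiyama–Kishi reaction), which tolerates esters and the free phenol, and make the required iodotriene by Stille coupling instead of alkyne hydrometalation. It sets out from iododiene 19 (step 8 is then not needed) together with aldehyde 15 and comes back to the route at 28. Stille coupling of 19 with (E)-1,2-bis(tributylstannyl)ethene (3 equiv, Pd2(dba)3, AsPh3, NMP, rt, dark) joins the alkenes with retention and gives methyl (2Z,4Z,6E)-7-(tributylstannyl)hepta-2,4,6-trienoate F1. Iododestannylation (I2, 1.0 equiv, CH2Cl2, −78 °C, dark) gives methyl (2Z,4Z,6E)-7-iodohepta-2,4,6-trienoate F2 with retention at the E alkene. CrCl2 (6 equiv) with NiCl2 (2 mol%) in DMSO/THF at rt then adds this iodotriene to aldehyde 15 chemoselectively and gives carbinol 28.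

**Step 7 (one-pot half-reduction / Z-olefination).** (Z)-3-Iodoacrolein can isomerise or undergo addition–elimination at the iodine-bearing carbon, and Z selectivity may erode in the presence of aluminium salts. Fallback: install the alkyne first, so that the aldehyde to be olefinated is the sturdier enynal. It sets out from 16 and comes back at 21, replacing steps 7 and 8. Sonogashira coupling of 16 with ethynyltrimethylsilane (Pd(PPh3)2Cl2, CuI, Et3N, THF, rt) gives ethyl (Z)-5-(trimethylsilyl)pent-2-en-4-ynoate F3. i-Bu2AlH (CH2Cl2, −78 °C) gives (Z)-5-(trimethylsilyl)pent-2-en-4-ynal F4. This is olefinated cold with 17, KN(SiMe3)2 and 18-crown-6 to methyl (2Z,4Z)-7-(trimethylsilyl)hepta-2,4-dien-6-ynoate F5. K2CO3 in MeOH at 0 °C removes the silyl group to give 21.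

**Step 11 (saponification on the finished trienone).** Hydroxide may add to the doubly activated triene or erode the Z,Z geometry, and the diacid is acid-sensitive on work-up. Fallback: change the order so that base never meets the trienone. It sets out from 28 and comes back at 31. Carbinol 28, whose trienoate is not yet conjugated to a ketone, is saponified (LiOH·H2O, THF/H2O, 0 °C; NaH2PO4 to pH 5, to avoid ionising the o-hydroxybenzylic alcohol). This gives (2Z,4Z,6E)-8-{3-[(2R,5E)-6-carboxyhex-5-en-2-yl]-2-hydroxy-5-methoxyphenyl}-8-hydroxyocta-2,4,6-trienoic acid F6. Neutral MnO2 oxidation (EtOAc, rt, dark; the diacid is washed off the oxide with EtOAc containing 1% AcOH) then forms the ketone last and gives 31 directly.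

Further compounds
F1 | step 9 | methyl (2Z,4Z,6E)-7-(tributylstannyl)hepta-2,4,6-trienoate | COC(=O)/C=C\C=C/C=C/[Sn](CCCC)(CCCC)CCCC
F2 | step 9 | methyl (2Z,4Z,6E)-7-iodohepta-2,4,6-trienoate | COC(=O)/C=C\C=C/C=C/I
F3 | step 7 | ethyl (Z)-5-(trimethylsilyl)pent-2-en-4-ynoate | CCOC(=O)/C=C\C#C[Si](C)(C)C
F4 | step 7 | (Z)-5-(trimethylsilyl)pent-2-en-4-ynal | O=C/C=C\C#C[Si](C)(C)C
F5 | step 7 | methyl (2Z,4Z)-7-(trimethylsilyl)hepta-2,4-dien-6-ynoate | COC(=O)/C=C\C=C/C#C[Si](C)(C)C
F6 | step 11 | (2Z,4Z,6E)-8-{3-[(2R,5E)-6-carboxyhex-5-en-2-yl]-2-hydroxy-5-methoxyphenyl}-8-hydroxyocta-2,4,6-trienoic acid | COc1cc(C(O)/C=C/C=C\C=C/C(=O)O)c(O)c([C@H](C)CC/C=C/C(=O)O)c1
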